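**Assumption:** the SMILES fixes only the three carbon stereocentres (1R,3R in the tetrahydroisoquinoline, 3R in the dihydroisoquinoline) and gives no descriptor for the two hindered isoquinoline–naphthalene axes. Structures are therefore written without axial descriptors; the atropo-diastereomers formed in steps 14 and 23 are separated by chromatography and the natural-configured ones carried on.

## Retrosynthetic overview

1. Korundamine A ⇐ global acid deprotection of a Boc/MOM-protected dimer, whose central naphthalene–naphthalene bond comes from a Suzuki coupling of a naphthyl boronate (tetrahydroisoquinoline half) with a naphthyl chloride (dihydroisoquinoline half).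
2. Each half ⇐ Suzuki coupling (C–I reacts, C–Cl survives) of one common chloronaphthyl boronate with a 5-iodo-tetrahydroisoquinoline or a 7-iodo-dihydroisoquinoline.
3. Common naphthalene ⇐ regiocontrolled Diels–Alder reaction of 2,6-dichlorobenzoquinone with a vinylketene acetal, then O-methylation, reduction, site-selective triflation and borylation.
4. Both nitrogen rings ⇐ Pictet–Spengler closure (an intramolecular Mannich reaction onto a free phenol) of (R)-arylisopropylamines made by aryl Grignard opening of an (R)-aziridine; the imine of the second half by N-chlorination/dehydrochlorination.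
5. Ring order: naphthalene carbocycle (Diels–Alder), then each nitrogen ring (Mannich), then the three biaryl bonds.

## Route

**Common naphthalene boronate (steps 1–7)**

Step 1
Reactants: 1 methyl 3-methylbut-2-enoate
Product: 2 1-methoxy-3-methyl-1-(trimethylsilyloxy)buta-1,3-diene
Conditions: LiN(iPr)2, THF, −78 °C; Me3SiCl, −78 °C → rt
Reagents that add atoms: chlorotrimethylsilane (C[Si](C)(C)Cl)
Why: γ-Deprotonation gives the extended dienolate, which is O-silylated to the vinylketene acetal (silyl dienol ether formation).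

Step 2
Reactants: 2 1-methoxy-3-methyl-1-(trimethylsilyloxy)buta-1,3-diene; 3 2,6-dichloro-1,4-benzoquinone
Product: 5 2-chloro-8-hydroxy-6-methylnaphthalene-1,4-dione, via cycloadduct 4 (not isolated)
Conditions: CH2Cl2, −30 °C → rt; then SiO2, rt
Reagents that add atoms: none
Why: Regiocontrolled Diels–Alder cycloaddition in which the CH2 terminus of the diene bonds to the unsubstituted quinone carbon and the acetal carbon to a chlorine-bearing one, so loss of HCl and MeOH on aromatisation leaves the phenol peri to the carbonyl that keeps the neighbouring chlorine.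

Step 3
Reactants: 5 2-chloro-8-hydroxy-6-methylnaphthalene-1,4-dione
Product: 6 2-chloro-8-methoxy-6-methylnaphthalene-1,4-dione
Conditions: MeI, Ag2O, CH2Cl2, rt, dark
Reagents that add atoms: iodomethane (CI)
Why: Ag2O-promoted Williamson O-methylation etherifies the chelated peri-hydroxyl without touching the chloroquinone.

Step 4
Reactants: 6 2-chloro-8-methoxy-6-methylnaphthalene-1,4-dione
Product: 7 2-chloro-8-methoxy-6-methylnaphthalene-1,4-diol
Conditions: Na2S2O4, EtOAc/H2O, rt, Ar; used directly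
Reagents that add atoms: none
Why: Dithionite reduction of a quinone to its hydroquinone is fast and leaves the aryl chloride alone.

Step 5
Reactants: 7 2-chloro-8-methoxy-6-methylnaphthalene-1,4-diol
Product: 8 3-chloro-4-hydroxy-5-methoxy-7-methylnaphthalen-1-yl trifluoromethanesulfonate
Conditions: Tf2O (1.0 equiv), iPr2NEt, CH2Cl2, −78 °C
Reagents that add atoms: trifluoromethanesulfonic anhydride (O=S(=O)(OS(=O)(=O)C(F)(F)F)C(F)(F)F)
Why: Site-selective O-sulfonylation, because the C4 hydroxyl is unhindered whereas the C1 hydroxyl is flanked by chlorine and hydrogen-bonded to the peri methoxy group.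

Step 6
Reactants: 8 3-chloro-4-hydroxy-5-methoxy-7-methylnaphthalen-1-yl trifluoromethanesulfonate
Product: 9 3-chloro-5-methoxy-4-(methoxymethoxy)-7-methylnaphthalen-1-yl trifluoromethanesulfonate
Conditions: MeOCH2Cl, iPr2NEt, Bu4NI (cat.), CH2Cl2, 0 → 40 °C
Reagents that add atoms: chloromethyl methyl ether (COCCl)
Why: Williamson-type acetalisation of the remaining naphthol gives a base-stable and acid-labile MOM ether.

Step 7
Reactants: 9 3-chloro-5-methoxy-4-(methoxymethoxy)-7-methylnaphthalen-1-yl trifluoromethanesulfonate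
Product: 10 2-[3-chloro-5-methoxy-4-(methoxymethoxy)-7-methylnaphthalen-1-yl]-4,4,5,5-tetramethyl-1,3,2-dioxaborolane
Conditions: B2pin2, Pd(dppf)Cl2 (5 mol %), KOAc, 1,4-dioxane, 85 °C
Reagents that add atoms: bis(pinacolato)diboron (CC1(C)OB(OC1(C)C)B1OC(C)(C)C(C)(C)O1)
Why: Miyaura borylation in which zerovalent palladium carrying dppf inserts into the C–OTf bond but not into the electron-rich C–Cl bond.

**Tetrahydroisoquinoline half (steps 8–15)**

Step 8
Reactants: 11 1-bromo-3,5-dimethoxybenzene; 12 tert-butyl (2R)-2-methylaziridine-1-carboxylate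
Product: 14 tert-butyl N-[(2R)-1-(3,5-dimethoxyphenyl)propan-2-yl]carbamate, via Grignard reagent 13 (not isolated)
Conditions: Mg, THF, reflux; then CuBr·SMe2 (10 mol %), 12, THF, −30 → 0 °C; aq. work-up
Reagents that add atoms: none
Why: Copper-catalysed SN2 ring opening of the activated aziridine at its unsubstituted CH2 carbon by the aryl Grignard reagent leaves the (R) stereocentre of 12 untouched.

Step 9
Reactants: 14 tert-butyl N-[(2R)-1-(3,5-dimethoxyphenyl)propan-2-yl]carbamate
Product: 15 5-[(2R)-2-aminopropyl]benzene-1,3-diol hydrobromide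
Conditions: 48% aq. HBr, AcOH, rt then reflux
Reagents that add atoms: hydrogen bromide (Br)
Why: Acidolysis removes the Boc group and bromide cleaves both aryl methyl ethers (SN2 ether cleavage) without affecting the stereocentre.

Step 10
Reactants: 15 5-[(2R)-2-aminopropyl]benzene-1,3-diol hydrobromide
Product: 17 (1R,3R)-1,3-dimethyl-1,2,3,4-tetrahydroisoquinoline-6,8-diol hydrobromide, via iminium ion 16 (not isolated)
Conditions: CH3CHO (1.2 equiv), KH2PO4/K2HPO4 buffer (pH 6), H2O/MeOH, 40 °C, Ar; recrystallisation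
Reagents that add atoms: acetaldehyde (CC=O)
Why: Pictet–Spengler reaction, i.e. an intramolecular Mannich reaction of the iminium ion with the resorcinol ring (both ortho sites equivalent), in which the new C1 methyl goes pseudo-axial to avoid the peri 8-OH while the C3 methyl stays equatorial, so the 1,3-trans (1R,3R) isomer predominates and the minor cis isomer is removed by recrystallisation.

Step 11
Reactants: 17 (1R,3R)-1,3-dimethyl-1,2,3,4-tetrahydroisoquinoline-6,8-diol hydrobromide
Product: 18 tert-butyl (1R,3R)-6,8-dihydroxy-1,3-dimethyl-3,4-dihydro-1H-isoquinoline-2-carboxylate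
Conditions: Boc2O, Et3N, MeOH, 45 °C; then K2CO3, MeOH, rt
Reagents that add atoms: di-tert-butyl dicarbonate (CC(C)(C)OC(=O)OC(=O)OC(C)(C)C)
Why: Carbamate formation on the more nucleophilic nitrogen, with any aryl carbonate cleaved by the carbonate wash.

Step 12
Reactants: 18 tert-butyl (1R,3R)-6,8-dihydroxy-1,3-dimethyl-3,4-dihydro-1H-isoquinoline-2-carboxylate
Product: 19 tert-butyl (1R,3R)-6,8-bis(methoxymethoxy)-1,3-dimethyl-3,4-dihydro-1H-isoquinoline-2-carboxylate
Conditions: NaH, MeOCH2Cl, DMF, 0 °C → rt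
Reagents that add atoms: chloromethyl methyl ether (COCCl)
Why: Williamson-type alkylation of both phenoxides, the sodium salt being reactive enough for the hindered 8-position.

Step 13
Reactants: 19 tert-butyl (1R,3R)-6,8-bis(methoxymethoxy)-1,3-dimethyl-3,4-dihydro-1H-isoquinoline-2-carboxylate
Product: 20 tert-butyl (1R,3R)-5-iodo-6,8-bis(methoxymethoxy)-1,3-dimethyl-3,4-dihydro-1H-isoquinoline-2-carboxylate
Conditions: NIS, MeCN, 0 °C → rt, dark
Reagents that add atoms: N-iodosuccinimide (O=C1CCC(=O)N1I)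
Why: Electrophilic aromatic iodination goes to C5 (para to the 8-oxygen and ortho to the 6-oxygen) and not to C7, which is wedged between two alkoxy groups.

Step 14
Reactants: 20 tert-butyl (1R,3R)-5-iodo-6,8-bis(methoxymethoxy)-1,3-dimethyl-3,4-dihydro-1H-isoquinoline-2-carboxylate; 10 2-[3-chloro-5-methoxy-4-(methoxymethoxy)-7-methylnaphthalen-1-yl]-4,4,5,5-tetramethyl-1,3,2-dioxaborolane
Product: 21 tert-butyl (1R,3R)-5-[3-chloro-5-methoxy-4-(methoxymethoxy)-7-methylnaphthalen-1-yl]-6,8-bis(methoxymethoxy)-1,3-dimethyl-3,4-dihydro-1H-isoquinoline-2-carboxylate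
Conditions: Pd(PPh3)4 (10 mol %), K3PO4, 1,4-dioxane/H2O, 90 °C; chromatographic separation of atropo-diastereomers
Reagents that add atoms: none
Why: Suzuki–Miyaura coupling in which zerovalent palladium carrying PPh3 inserts only into the C–I bond and leaves the C–Cl bond for later.

Step 15
Reactants: 21 tert-butyl (1R,3R)-5-[3-chloro-5-methoxy-4-(methoxymethoxy)-7-methylnaphthalen-1-yl]-6,8-bis(methoxymethoxy)-1,3-dimethyl-3,4-dihydro-1H-isoquinoline-2-carboxylate
Product: 22 tert-butyl (1R,3R)-5-[5-methoxy-4-(methoxymethoxy)-7-methyl-3-(4,4,5,5-tetramethyl-1,3,2-dioxaborolan-2-yl)naphthalen-1-yl]-6,8-bis(methoxymethoxy)-1,3-dimethyl-3,4-dihydro-1H-isoquinoline-2-carboxylate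
Conditions: B2pin2, Pd2(dba)3 (3 mol %), XPhos, KOAc, 1,4-dioxane, 100 °C
Reagents that add atoms: bis(pinacolato)diboron (CC1(C)OB(OC1(C)C)B1OC(C)(C)C(C)(C)O1)
Why: Miyaura borylation of the aryl chloride, enabled by the bulky electron-rich phosphine XPhos, with KOAc too weak a base to trigger Suzuki homocoupling.

**Dihydroisoquinoline half (steps 16–23)**

Step 16
Reactants: 23 3-bromo-5-methoxyphenol
Product: 24 1-bromo-3-methoxy-5-(methoxymethoxy)benzene
Conditions: MeOCH2Cl, iPr2NEt, CH2Cl2, 0 °C → rt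
Reagents that add atoms: chloromethyl methyl ether (COCCl)
Why: Williamson-type acetalisation gives a MOM ether that tolerates Grignard formation and later directs lithiation.

Step 17
Reactants: 24 1-bromo-3-methoxy-5-(methoxymethoxy)benzene; 12 tert-butyl (2R)-2-methylaziridine-1-carboxylate
Product: 26 tert-butyl N-[(2R)-1-[3-methoxy-5-(methoxymethoxy)phenyl]propan-2-yl]carbamate, via Grignard reagent 25 (not isolated)
Conditions: Mg, THF, 40 °C; then CuBr·SMe2 (10 mol %), 12, THF, −30 → 0 °C; aq. work-up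
Reagents that add atoms: none
Why: Copper-catalysed SN2 opening of the aziridine at CH2 as in step 8, so the (R) centre is carried over unchanged.

Step 18
Reactants: 26 tert-butyl N-[(2R)-1-[3-methoxy-5-(methoxymethoxy)phenyl]propan-2-yl]carbamate
Product: 28 tert-butyl N-[(2R)-1-[4-iodo-3-methoxy-5-(methoxymethoxy)phenyl]propan-2-yl]carbamate, via dilithio species 27 (not isolated)
Conditions: n-BuLi (2.3 equiv), THF, −78 → 0 °C; I2, THF, −78 °C → rt; aq. Na2S2O3
Reagents that add atoms: iodine (II)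
Why: Directed ortho-metalation, in which after N–H deprotonation the second equivalent of n-BuLi removes the ring proton flanked by both the OMe and OMOM groups and iodine traps the aryllithium.

Step 19
Reactants: 28 tert-butyl N-[(2R)-1-[4-iodo-3-methoxy-5-(methoxymethoxy)phenyl]propan-2-yl]carbamate
Product: 29 5-[(2R)-2-aminopropyl]-2-iodo-3-methoxyphenol hydrochloride
Conditions: 3 M HCl in MeOH, rt
Reagents that add atoms: hydrogen chloride (Cl)
Why: Acidolysis of the Boc group and acid-catalysed acetal exchange of the MOM ether free the amine and the one phenol needed to steer the ring closure.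

Step 20
Reactants: 29 5-[(2R)-2-aminopropyl]-2-iodo-3-methoxyphenol hydrochloride
Product: 31 (3R)-7-iodo-8-methoxy-1,3-dimethyl-1,2,3,4-tetrahydroisoquinolin-6-ol, via iminium ion 30 (not isolated)
Conditions: CH3CHO (1.2 equiv), KH2PO4/K2HPO4 buffer (pH 6.5), H2O/MeOH, 45 °C, Ar; then aq. NaHCO3; chromatography
Reagents that add atoms: acetaldehyde (CC=O)
Why: Pictet–Spengler (intramolecular Mannich) closure in which, in protic buffer, the iminium ion attacks para to the free and partly ionised phenol, placing OH at C6 and OMe at C8; the C1 configuration does not matter because step 22 makes C1 sp2, and C3 (R) comes from 12.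

Step 21
Reactants: 31 (3R)-7-iodo-8-methoxy-1,3-dimethyl-1,2,3,4-tetrahydroisoquinolin-6-ol
Product: 32 (3R)-7-iodo-8-methoxy-6-(methoxymethoxy)-1,3-dimethyl-1,2,3,4-tetrahydroisoquinoline
Conditions: NaH (1.05 equiv), DMF, −20 °C; MeOCH2Cl (1.05 equiv), −20 → 0 °C; aq. NH4Cl
Reagents that add atoms: chloromethyl methyl ether (COCCl)
Why: Chemoselective Williamson-type O-alkylation, since one equivalent of NaH forms only the phenoxide, which outruns the hindered neutral nitrogen, and any N-CH2OMe aminal reverts on aqueous work-up.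

Step 22
Reactants: 32 (3R)-7-iodo-8-methoxy-6-(methoxymethoxy)-1,3-dimethyl-1,2,3,4-tetrahydroisoquinoline
Product: 34 (3R)-7-iodo-8-methoxy-6-(methoxymethoxy)-1,3-dimethyl-3,4-dihydroisoquinoline, via N-chloroamine 33 (not isolated)
Conditions: NCS, CH2Cl2, 0 °C; then DBU, rt
Reagents that add atoms: none
Why: N-Chlorination followed by base-induced E2 dehydrochlorination removes the acidic benzylic C1–H to give the aryl-conjugated cyclic imine and leaves C3 untouched.

Step 23
Reactants: 34 (3R)-7-iodo-8-methoxy-6-(methoxymethoxy)-1,3-dimethyl-3,4-dihydroisoquinoline; 10 2-[3-chloro-5-methoxy-4-(methoxymethoxy)-7-methylnaphthalen-1-yl]-4,4,5,5-tetramethyl-1,3,2-dioxaborolane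
Product: 35 (3R)-7-[3-chloro-5-methoxy-4-(methoxymethoxy)-7-methylnaphthalen-1-yl]-8-methoxy-6-(methoxymethoxy)-1,3-dimethyl-3,4-dihydroisoquinoline
Conditions: Pd(PPh3)4 (10 mol %), K3PO4, 1,4-dioxane/H2O, 95 °C; chromatographic separation of atropo-diastereomers
Reagents that add atoms: none
Why: Suzuki–Miyaura coupling that is chemoselective for C–I over C–Cl, with the imine stable to aqueous phosphate.

**Union and deprotection (steps 24–25)**

Step 24
Reactants: 22 tert-butyl (1R,3R)-5-[5-methoxy-4-(methoxymethoxy)-7-methyl-3-(4,4,5,5-tetramethyl-1,3,2-dioxaborolan-2-yl)naphthalen-1-yl]-6,8-bis(methoxymethoxy)-1,3-dimethyl-3,4-dihydro-1H-isoquinoline-2-carboxylate; 35 (3R)-7-[3-chloro-5-methoxy-4-(methoxymethoxy)-7-methylnaphthalen-1-yl]-8-methoxy-6-(methoxymethoxy)-1,3-dimethyl-3,4-dihydroisoquinoline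
Product: 36 N-Boc-penta-O-MOM-korundamine A
Conditions: Pd(OAc)2 (8 mol %), SPhos, K3PO4, toluene/H2O, 100 °C
Reagents that add atoms: none
Why: Suzuki–Miyaura coupling of an aryl chloride enabled by SPhos, in which only the cross-product can form because 22 has no halide and 35 no boron, and the new central axis has only two ortho substituents and rotates freely.

Step 25
Reactants: 36 N-Boc-penta-O-MOM-korundamine A
Product: 37 korundamine A
Conditions: 3 M HCl in MeOH, 45 °C, Ar; then aq. NaHCO3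
Reagents that add atoms: none
Why: Acid-catalysed acetal exchange removes all five MOM ethers and acidolysis removes the Boc group, while the cyclic imine survives as its iminium salt and no stereocentre is touched.

## Compound list

1 | methyl 3-methylbut-2-enoate | COC(=O)C=C(C)C | starting material
2 | 1-methoxy-3-methyl-1-(trimethylsilyloxy)buta-1,3-diene | COC(O[Si](C)(C)C)=CC(C)=C | intermediate
3 | 2,6-dichloro-1,4-benzoquinone | O=C1C=C(Cl)C(=O)C(Cl)=C1 | starting material
4 | 2,8a-dichloro-8-methoxy-6-methyl-8-(trimethylsilyloxy)-4a,5,8,8a-tetrahydronaphthalene-1,4-dione (racemic cycloadduct, not isolated) | COC1(O[Si](C)(C)C)C=C(C)CC2C(=O)C=C(Cl)C(=O)C12Cl | intermediate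
5 | 2-chloro-8-hydroxy-6-methylnaphthalene-1,4-dione | Cc1cc(O)c2c(c1)C(=O)C=C(Cl)C2=O | intermediate
6 | 2-chloro-8-methoxy-6-methylnaphthalene-1,4-dione | COc1cc(C)cc2c1C(=O)C(Cl)=CC2=O | intermediate
7 | 2-chloro-8-methoxy-6-methylnaphthalene-1,4-diol | COc1cc(C)cc2c(O)cc(Cl)c(O)c12 | intermediate
8 | 3-chloro-4-hydroxy-5-methoxy-7-methylnaphthalen-1-yl trifluoromethanesulfonate | COc1cc(C)cc2c(OS(=O)(=O)C(F)(F)F)cc(Cl)c(O)c12 | intermediate
9 | 3-chloro-5-methoxy-4-(methoxymethoxy)-7-methylnaphthalen-1-yl trifluoromethanesulfonate | COCOc1c(Cl)cc(OS(=O)(=O)C(F)(F)F)c2cc(C)cc(OC)c12 | intermediate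
10 | 2-[3-chloro-5-methoxy-4-(methoxymethoxy)-7-methylnaphthalen-1-yl]-4,4,5,5-tetramethyl-1,3,2-dioxaborolane | COCOc1c(Cl)cc(B2OC(C)(C)C(C)(C)O2)c2cc(C)cc(OC)c12 | intermediate
11 | 1-bromo-3,5-dimethoxybenzene | COc1cc(Br)cc(OC)c1 | starting material
12 | tert-butyl (2R)-2-methylaziridine-1-carboxylate | C[C@@H]1CN1C(=O)OC(C)(C)C | starting material
13 | (3,5-dimethoxyphenyl)magnesium bromide (not isolated) | COc1cc(OC)cc([Mg]Br)c1 | intermediate
14 | tert-butyl N-[(2R)-1-(3,5-dimethoxyphenyl)propan-2-yl]carbamate | COc1cc(C[C@@H](C)NC(=O)OC(C)(C)C)cc(OC)c1 | intermediate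
15 | 5-[(2R)-2-aminopropyl]benzene-1,3-diol hydrobromide | C[C@@H](N)Cc1cc(O)cc(O)c1.Br | intermediate
16 | (2R)-1-(3,5-dihydroxyphenyl)-N-ethylidenepropan-2-aminium bromide (not isolated) | CC=[NH+][C@H](C)Cc1cc(O)cc(O)c1.[Br-] | intermediate
17 | (1R,3R)-1,3-dimethyl-1,2,3,4-tetrahydroisoquinoline-6,8-diol hydrobromide | Oc1cc(O)c2c(c1)C[C@@H](C)N[C@@H]2C.Br | intermediate
18 | tert-butyl (1R,3R)-6,8-dihydroxy-1,3-dimethyl-3,4-dihydro-1H-isoquinoline-2-carboxylate | Oc1cc(O)c2c(c1)C[C@@H](C)N(C(=O)OC(C)(C)C)[C@@H]2C | intermediate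
19 | tert-butyl (1R,3R)-6,8-bis(methoxymethoxy)-1,3-dimethyl-3,4-dihydro-1H-isoquinoline-2-carboxylate | COCOc1cc(OCOC)c2c(c1)C[C@@H](C)N(C(=O)OC(C)(C)C)[C@@H]2C | intermediate
20 | tert-butyl (1R,3R)-5-iodo-6,8-bis(methoxymethoxy)-1,3-dimethyl-3,4-dihydro-1H-isoquinoline-2-carboxylate | COCOc1cc(OCOC)c2c(c1I)C[C@@H](C)N(C(=O)OC(C)(C)C)[C@@H]2C | intermediate
21 | tert-butyl (1R,3R)-5-[3-chloro-5-methoxy-4-(methoxymethoxy)-7-methylnaphthalen-1-yl]-6,8-bis(methoxymethoxy)-1,3-dimethyl-3,4-dihydro-1H-isoquinoline-2-carboxylate | COCOc1cc(OCOC)c2c(c1-c1cc(Cl)c(OCOC)c3c(OC)cc(C)cc13)C[C@@H](C)N(C(=O)OC(C)(C)C)[C@@H]2C | intermediate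
22 | tert-butyl (1R,3R)-5-[5-methoxy-4-(methoxymethoxy)-7-methyl-3-(4,4,5,5-tetramethyl-1,3,2-dioxaborolan-2-yl)naphthalen-1-yl]-6,8-bis(methoxymethoxy)-1,3-dimethyl-3,4-dihydro-1H-isoquinoline-2-carboxylate | COCOc1cc(OCOC)c2c(c1-c1cc(B3OC(C)(C)C(C)(C)O3)c(OCOC)c3c(OC)cc(C)cc13)C[C@@H](C)N(C(=O)OC(C)(C)C)[C@@H]2C | intermediate
23 | 3-bromo-5-methoxyphenol | COc1cc(O)cc(Br)c1 | starting material
24 | 1-bromo-3-methoxy-5-(methoxymethoxy)benzene | COCOc1cc(Br)cc(OC)c1 | intermediate
25 | [3-methoxy-5-(methoxymethoxy)phenyl]magnesium bromide (not isolated) | COCOc1cc([Mg]Br)cc(OC)c1 | intermediate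
26 | tert-butyl N-[(2R)-1-[3-methoxy-5-(methoxymethoxy)phenyl]propan-2-yl]carbamate | COCOc1cc(C[C@@H](C)NC(=O)OC(C)(C)C)cc(OC)c1 | intermediate
27 | tert-butyl N-lithio-N-[(2R)-1-[4-lithio-3-methoxy-5-(methoxymethoxy)phenyl]propan-2-yl]carbamate (not isolated) | [Li]c1c(OC)cc(C[C@@H](C)N([Li])C(=O)OC(C)(C)C)cc1OCOC | intermediate
28 | tert-butyl N-[(2R)-1-[4-iodo-3-methoxy-5-(methoxymethoxy)phenyl]propan-2-yl]carbamate | COCOc1cc(C[C@@H](C)NC(=O)OC(C)(C)C)cc(OC)c1I | intermediate
29 | 5-[(2R)-2-aminopropyl]-2-iodo-3-methoxyphenol hydrochloride | COc1cc(C[C@@H](C)N)cc(O)c1I.Cl | intermediate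
30 | (2R)-N-ethylidene-1-(3-hydroxy-4-iodo-5-methoxyphenyl)propan-2-aminium chloride (not isolated) | CC=[NH+][C@H](C)Cc1cc(O)c(I)c(OC)c1.[Cl-] | intermediate
31 | (3R)-7-iodo-8-methoxy-1,3-dimethyl-1,2,3,4-tetrahydroisoquinolin-6-ol (C1 epimers) | COc1c(I)c(O)cc2c1C(C)N[C@H](C)C2 | intermediate
32 | (3R)-7-iodo-8-methoxy-6-(methoxymethoxy)-1,3-dimethyl-1,2,3,4-tetrahydroisoquinoline (C1 epimers) | COCOc1cc2c(c(OC)c1I)C(C)N[C@H](C)C2 | intermediate
33 | (3R)-2-chloro-7-iodo-8-methoxy-6-(methoxymethoxy)-1,3-dimethyl-1,2,3,4-tetrahydroisoquinoline (not isolated) | COCOc1cc2c(c(OC)c1I)C(C)N(Cl)[C@H](C)C2 | intermediate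
34 | (3R)-7-iodo-8-methoxy-6-(methoxymethoxy)-1,3-dimethyl-3,4-dihydroisoquinoline | COCOc1cc2c(c(OC)c1I)C(C)=N[C@H](C)C2 | intermediate
35 | (3R)-7-[3-chloro-5-methoxy-4-(methoxymethoxy)-7-methylnaphthalen-1-yl]-8-methoxy-6-(methoxymethoxy)-1,3-dimethyl-3,4-dihydroisoquinoline | COCOc1cc2c(c(OC)c1-c1cc(Cl)c(OCOC)c3c(OC)cc(C)cc13)C(C)=N[C@H](C)C2 | intermediate
36 | N-Boc-penta-O-MOM-korundamine A (tetrahydroisoquinoline N-Boc; MOM on both isoquinoline 6-O, the 8-O of the tetrahydroisoquinoline and both naphthol oxygens) | COCOc1cc(OCOC)c2c(c1-c1cc(-c3cc(-c4c(OCOC)cc5c(c4OC)C(C)=N[C@H](C)C5)c4cc(C)cc(OC)c4c3OCOC)c(OCOC)c3c(OC)cc(C)cc13)C[C@@H](C)N(C(=O)OC(C)(C)C)[C@@H]2C | intermediate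
37 | korundamine A | COc1c2c(cc(O)c1-c1cc(-c3cc(-c4c(O)cc(O)c5c4C[C@@H](C)N[C@@H]5C)c4cc(C)cc(OC)c4c3O)c(O)c3c(OC)cc(C)cc13)C[C@@H](C)N=C2C | target

## Step count and risk

Total step count: 25. Longest linear sequence: 11 steps (steps 1–7, 14, 15, 24, 25). The two isoquinoline branches are 10 steps each to the target.

The three steps most likely to fail:

**Step 5 (site-selective mono-triflation of hydroquinone 7).** The more acidic chlorine-flanked hydroxyl could compete and give the wrong or the bis-triflate. The fallback sets out from 7 and differentiates the hydroxyls stepwise. t-BuMe2SiCl/imidazole in DMF silylates only the unhindered C4 hydroxyl to give 4-[tert-butyl(dimethyl)silyl]oxy-2-chloro-8-methoxy-6-methylnaphthalen-1-ol F1. MeOCH2Cl/iPr2NEt then caps the peri hydroxyl to give tert-butyl{[3-chloro-5-methoxy-4-(methoxymethoxy)-7-methylnaphthalen-1-yl]oxy}dimethylsilane F2. Bu4NF releases 3-chloro-5-methoxy-4-(methoxymethoxy)-7-methylnaphthalen-1-ol F3, whose single hydroxyl is triflated (Tf2O, pyridine) to come back to the route at 9.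

**Step 20 (regiochemistry of the Mannich closure, para against ortho to the phenol).** If the ortho-cyclised isomer is formed in quantity, the fallback sets out from 14 and makes the ring closure regiochemically degenerate. Compound 14 is lithiated between its two methoxy groups (n-BuLi, 2.3 equiv) to the N,4-dilithio carbamate F4 and quenched with I2 to give tert-butyl N-[(2R)-1-(4-iodo-3,5-dimethoxyphenyl)propan-2-yl]carbamate F5. BBr3 (CH2Cl2, −78 °C → rt, then MeOH) removes both methyl ethers and the Boc group to give 5-[(2R)-2-aminopropyl]-2-iodobenzene-1,3-diol hydrobromide F6. Acetaldehyde in phosphate buffer closes the ring through the N-ethylidene iminium bromide F7; the two ortho sites are now equivalent, so only (3R)-7-iodo-1,3-dimethyl-1,2,3,4-tetrahydroisoquinoline-6,8-diol F8 can form. The unhindered 6-OH is alkylated selectively (NaH 1 equiv, MeOCH2Cl 1 equiv, −40 °C; the 8-OH is shielded by the peri C1 methyl group) to give (3R)-7-iodo-6-(methoxymethoxy)-1,3-dimethyl-1,2,3,4-tetrahydroisoquinolin-8-ol F9. Me3SiCHN2 in MeOH/toluene methylates the remaining phenol, without touching the amine, to come back to the route at 32.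

**Step 23 (Suzuki coupling of the doubly ortho-oxygenated iodide 34, which also carries the imine).** Steric hindrance, deiodination and deboronation of 10 could make it low-yielding. The fallback sets out from 32 and inverts the polarity before the amine is oxidised. iPrMgCl·LiCl (2.2 equiv; N–H deprotonation, then I/Mg exchange) followed by ZnCl2 gives the N-(chloromagnesio)-7-(chlorozincio) derivative of 32 F10. Negishi coupling of this with triflate 9 (Pd(dppf)Cl2, THF, 60 °C; the C–Cl bond is inert) gives (3R)-7-[3-chloro-5-methoxy-4-(methoxymethoxy)-7-methylnaphthalen-1-yl]-8-methoxy-6-(methoxymethoxy)-1,3-dimethyl-1,2,3,4-tetrahydroisoquinoline F11. NCS converts this into its N-chloro derivative F12, and DBU eliminates HCl to come back to the route at 35.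

## Further compounds

F1 | step 5 | 4-[tert-butyl(dimethyl)silyl]oxy-2-chloro-8-methoxy-6-methylnaphthalen-1-ol | COc1cc(C)cc2c(O[Si](C)(C)C(C)(C)C)cc(Cl)c(O)c12
F2 | step 5 | tert-butyl{[3-chloro-5-methoxy-4-(methoxymethoxy)-7-methylnaphthalen-1-yl]oxy}dimethylsilane | COCOc1c(Cl)cc(O[Si](C)(C)C(C)(C)C)c2cc(C)cc(OC)c12
F3 | step 5 | 3-chloro-5-methoxy-4-(methoxymethoxy)-7-methylnaphthalen-1-ol | COCOc1c(Cl)cc(O)c2cc(C)cc(OC)c12
F4 | step 20 | tert-butyl N-lithio-N-[(2R)-1-(4-lithio-3,5-dimethoxyphenyl)propan-2-yl]carbamate | [Li]c1c(OC)cc(C[C@@H](C)N([Li])C(=O)OC(C)(C)C)cc1OC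
F5 | step 20 | tert-butyl N-[(2R)-1-(4-iodo-3,5-dimethoxyphenyl)propan-2-yl]carbamate | COc1cc(C[C@@H](C)NC(=O)OC(C)(C)C)cc(OC)c1I
F6 | step 20 | 5-[(2R)-2-aminopropyl]-2-iodobenzene-1,3-diol hydrobromide | C[C@@H](N)Cc1cc(O)c(I)c(O)c1.Br
F7 | step 20 | (2R)-1-(3,5-dihydroxy-4-iodophenyl)-N-ethylidenepropan-2-aminium bromide | CC=[NH+][C@H](C)Cc1cc(O)c(I)c(O)c1.[Br-]
F8 | step 20 | (3R)-7-iodo-1,3-dimethyl-1,2,3,4-tetrahydroisoquinoline-6,8-diol | CC1N[C@H](C)Cc2cc(O)c(I)c(O)c12
F9 | step 20 | (3R)-7-iodo-6-(methoxymethoxy)-1,3-dimethyl-1,2,3,4-tetrahydroisoquinolin-8-ol | COCOc1cc2c(c(O)c1I)C(C)N[C@H](C)C2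
F10 | step 23 | N-(chloromagnesio)-7-(chlorozincio) derivative of 32 | COCOc1cc2c(c(OC)c1[Zn]Cl)C(C)N([Mg]Cl)[C@H](C)C2
F11 | step 23 | (3R)-7-[3-chloro-5-methoxy-4-(methoxymethoxy)-7-methylnaphthalen-1-yl]-8-methoxy-6-(methoxymethoxy)-1,3-dimethyl-1,2,3,4-tetrahydroisoquinoline | COCOc1cc2c(c(OC)c1-c1cc(Cl)c(OCOC)c3c(OC)cc(C)cc13)C(C)N[C@H](C)C2
F12 | step 23 | (3R)-2-chloro-7-[3-chloro-5-methoxy-4-(methoxymethoxy)-7-methylnaphthalen-1-yl]-8-methoxy-6-(methoxymethoxy)-1,3-dimethyl-1,2,3,4-tetrahydroisoquinoline | COCOc1cc2c(c(OC)c1-c1cc(Cl)c(OCOC)c3c(OC)cc(C)cc13)C(C)N(Cl)[C@H](C)C2
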